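**Z ledger.** Start from the Z left over. Each X gone holds one Z as E, or two in the missing balance, so Z used is two per X gone, less E. In a flask with Z as limiting reagent, the end comes where Z used equals the charge. E then equals the Z ceiling, two minus the equivalents of Z, which is 70.0% for oak, less two for each X left.

| flask | X | Z | temperature | remark | time |
|---|---|---|---|---|---|
| blue | 0.035 M | 1.5 equiv | 105 °C | run made earlier |  |
| green | 0.035 M | 2.2 equiv | 140 °C | run made earlier |  |
| ochre | 0.035 M | 4.4 equiv | 105 °C | run made earlier |  |
| oak | 0.035 M | 1.30 equiv |  | at 110 °C until 2.0 h, from then on at 170 °C | 4.0 h |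
| ash | 0.035 M | 3.90 equiv |  | at 170 °C throughout | 4.0 h |

| run | time / min | E / % | X / % |
|---|---|---|---|
| blue | 15.0 | 35.3 | 61.4 |
| blue | 40.0 | 48.3 | 34.5 |
| blue | 80.0 | 52.5 | 18.9 |
| blue | 120 | 49.3 | 14.5 |
| green | 2.50 | 56.2 | 28.9 |
| green | 5.00 | 53.6 | 13.4 |
| green | 12.0 | 36.1 | 1.6 |
| green | 25.0 | 18.7 | 0.3 |
| ochre | 10.0 | 49.3 | 35.6 |
| ochre | 20.0 | 51.0 | 14.4 |
| ochre | 50.0 | 26.3 | 2.3 |
| ochre | 120 | 5.7 | 0 |

(readings scatter by 1 percentage point)

- the winner by amount of E, in percent of the X charged; "neither" if no more than 2 percentage points parts them (oak / ash / neither)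
- how much E is there at the end, in percent of the X charged: oak
- how much E is there at the end, in percent of the X charged: ash

**Oak bracket.** Reckon the correction, the leftover X. Green at X 13.4% shows E 53.6% and ochre at X 14.4% shows E 51.0%, so these two runs read close at like X, though they differ in [Z] and temperature; take ochre's readings as a guide for oak. Ochre's Z used reads 79.5%, 120%, 169%. Z used per X gone steepens from 1.92 to 4.04. Oak's 1.30 equiv falls in the later interval. The later chord overstates leftover X, at 12.0%, so on these scattered readings the lower bound for oak's E is 46.0%. The earlier slope continued understates it, at 9.30%, so the upper bound reads 51.4%.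

**Ash bracket.** Ash's ceiling is −190%, below zero. Green's E reads as halving in about 13.2 min, far shorter than 4.0 h, and ash is hotter than green and richer in Z. Put ash near zero.

**The forecast.** It says oak, with oak 52% and ash 0%: “the remaining Z is used up quickly, mostly on E”. Its oak figure stands just above my bracket, by less than the scatter of 1 percentage point.

**The result.** The winner is oak, with oak 49.4% and ash 0%. Oak ends with Z 0% and X 10.3%, and its ceiling less two per X gives 49.4%.

    X + Z → E (k = 1.07 M⁻¹ min⁻¹, Ea = 91.0 kJ mol⁻¹)
    Z + E → Q (k = 0.451 M⁻¹ min⁻¹, Ea = 85.0 kJ mol⁻¹)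
    Z + E → G (k = 0.0145 M⁻¹ min⁻¹, Ea = 85.0 kJ mol⁻¹)
    (constants at 110 °C)

**The reason.** The equivalents of Z are the main reason for ash's 0%: ash run on oak's Z gives 52.9%. The forecast's oak figure would fail if oak's Z rose to 1.43 equiv, where E has moved by 5 points.

**Next flask.** In a neighbour flask, oak with 2.20 equiv of Z, the ceiling is −20.0%, so expect no E and 9.09% of its own Z charge left. Computed, that neighbour flask holds E 0% and Z 9.09%.

Readings and results were computed for substances that don't exist; noise was put on by code.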